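**Retrosynthetic overview**
1. Ring B oxygens: target 14 ⇐ allylic alcohol 11 (singlet-oxygen ene / Kornblum–DeLaMare forms C7–O and moves the alkene to C8=C9) ⇐ enone 10 (Luche reduction sets C6) ⇐ 7-ene 9 (allylic C–H oxidation at C6).
2. C13–O: hydroxy-lactone 9 ⇐ butenolide 7 by enantioselective conjugate borylation and C–B to C–O oxidation.
3. Rings A and B: 7 ⇐ acyclic butenolide triene 6 by one enantioselective proton-initiated bicyclisation (sets C5, C9, C10).
4. Lactone ring: 6 ⇐ α-hydroxy ketone 3 + Ph3P=C=C=O; 3 ⇐ farnesylacetone 1.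
5. Ring order: lactone ring first, then rings A and B together, then oxygenation of ring B.

Assumption: the enantiomer of the chiral catalyst in step 3 is written for the sense of induction expected by analogy with the closest known substrates; if a first run shows the opposite sense, the mirror-image catalyst is used. In step 4 the sense of induction is to be established on a first run.

Labdane numbering is used throughout; the target belongs to the ent-labdane series (5R,10R).

**Step 1**
Reactants: 1 (5E,9E)-6,10,14-trimethylpentadeca-5,9,13-trien-2-one (farnesylacetone)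
Product: 3 (5E,9E)-1-hydroxy-6,10,14-trimethylpentadeca-5,9,13-trien-2-one, via terminal potassium enolate 2 (not isolated)
Conditions: KN(SiMe3)2, THF, −78 °C; then 2-(phenylsulfonyl)-3-phenyloxaziridine, −78 °C; AcOH
Reagents that add atoms: 2-(phenylsulfonyl)-3-phenyloxaziridine, O=S(=O)(N1OC1c1ccccc1)c1ccccc1
Why: Kinetic deprotonation of the methyl ketone on the CH3 side gives the terminal enolate, which takes up electrophilic oxygen from the oxaziridine (Davis enolate hydroxylation); no stereocentre is formed and the three trisubstituted alkenes are inert.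

**Step 2**
Reactants: 3 (5E,9E)-1-hydroxy-6,10,14-trimethylpentadeca-5,9,13-trien-2-one; 4 (triphenylphosphoranylidene)ketene
Product: 6 4-[(3E,7E)-4,8,12-trimethyltrideca-3,7,11-trien-1-yl]furan-2(5H)-one, via phosphorus ylide ester 5 (not isolated)
Conditions: toluene, 90 °C
Reagents that add atoms: none
Why: The hydroxyl adds to the ketene to give a stabilised ester ylide, which closes the butenolide by intramolecular Wittig olefination of the ketone (Bestmann butenolide synthesis).

**Step 3**
Reactants: 6 4-[(3E,7E)-4,8,12-trimethyltrideca-3,7,11-trien-1-yl]furan-2(5H)-one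
Product: 7 (5R,9R,10R)-labda-7,13-dien-15,16-olide (trans-decalin; H-5 and H-9 both anti to the C10 methyl)
Conditions: (R,R)-imidodiphosphorimidate Brønsted acid (two 3,3'-diaryl-BINOL phosphoryl units joined through nitrogen, N-triflyl groups on phosphorus; 3 mol %), (CF3)3COH, −20 °C
Reagents that add atoms: none
Why: Proposed new method: the confined chiral acid protonates the terminal trisubstituted alkene of the chair–chair folded (E,E)-triene inside its anion pocket, the two anti additions across the E alkenes close ring A and then ring B to the trans-decalin with H-5 and H-9 anti to the C10 methyl (the catalyst antipode fixes 5R,9R,10R), and because the conjugated butenolide is neither nucleophilic nor basic the C8 cation ends by loss of the axial C7 proton to the counter-anion to give the 7,8-alkene; the closest known reaction type is the catalytic asymmetric proton-initiated polyene cyclisation of homofarnesol to ambroxide with this acid class, where a hydroxyl group rather than proton loss ends the cascade, and the 7-ene outcome follows the superacid cyclisation of farnesyl esters to drimenol derivatives.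

**Step 4**
Reactants: 7 (5R,9R,10R)-labda-7,13-dien-15,16-olide
Product: 9 (5R,9R,10R,13S)-13-hydroxylabd-7-en-15,16-olide, via tertiary pinacol boronate 8 (not isolated)
Conditions: CuCl (5 mol %), NaOt-Bu (8 mol %), C2-symmetric 2,3-bis(tert-butylmethylphosphino)quinoxaline (6 mol %, with the enantiomer chosen for the drawn C13 configuration), B2pin2, MeOH, THF, 25 °C; then NaBO3·4H2O, THF/H2O, 25 °C
Reagents that add atoms: bis(pinacolato)diboron, CC1(C)OB(OC1(C)C)B1OC(C)(C)C(C)(C)O1 (boron group of intermediate 8); sodium perborate tetrahydrate, [Na+].[Na+].O[B-]1(O)OO[B-](O)(O)OO1 (oxygen of the C13 hydroxyl)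
Why: Copper-catalysed enantioselective conjugate borylation puts boron on the β-carbon C13 of the butenolide on the face chosen by the bisphosphine, and perborate oxidation replaces C–B by C–O with retention, which sets 13S and leaves the unactivated 7,8-alkene alone.

**Step 5**
Reactants: 9 (5R,9R,10R,13S)-13-hydroxylabd-7-en-15,16-olide
Product: 10 (5R,9R,10S,13S)-13-hydroxy-6-oxolabd-7-en-15,16-olide
Conditions: CrO3, 3,5-dimethylpyrazole, CH2Cl2, −20 °C
Reagents that add atoms: chromium trioxide, O=[Cr](=O)=O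
Why: Allylic C–H oxidation (Salmond-type CrO3–dimethylpyrazole) converts the ring allylic methylene C6 next to the trisubstituted alkene into the 7-en-6-one; no stereocentre is made and the tertiary alcohol and lactone are inert.

**Step 6**
Reactants: 10 (5R,9R,10S,13S)-13-hydroxy-6-oxolabd-7-en-15,16-olide
Product: 11 (5R,6S,9R,10S,13S)-6,13-dihydroxylabd-7-en-15,16-olide (6-OH cis to the C10 methyl)
Conditions: NaBH4, CeCl3·7H2O, MeOH, −78 °C
Reagents that add atoms: none
Why: Luche 1,2-reduction delivers hydride to the C6 ketone from the face opposite the C10 methyl and the axial C4 methyl, so the new hydroxyl stands cis to the C10 methyl as in the target, and the lactone survives at −78 °C.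

**Step 7**
Reactants: 11 (5R,6S,9R,10S,13S)-6,13-dihydroxylabd-7-en-15,16-olide
Product: 14 (5R,6R,10R,13S)-6,13-dihydroxy-7-oxolabd-8-en-15,16-olide (target), via allylic hydroperoxide 12 (not isolated), via allylic peracetate 13 (not isolated)
Conditions: O2, hν, 5,10,15,20-tetraphenylporphyrin (1 mol %), CH2Cl2/MeOH, −20 °C; then Ac2O, pyridine, CH2Cl2, 0 °C
Reagents that add atoms: dioxygen, O=O; acetic anhydride, CC(=O)OC(C)=O (acetyl group of intermediate 13 only)
Why: In the Schenck ene reaction singlet oxygen bonds to C7 on the open face (anti to the C10 methyl) and removes the axial H-9 on that same face, which moves the alkene to C8=C9, and Kornblum–DeLaMare dehydration of the acetylated hydroperoxide then gives the C7 ketone; C6 keeps its configuration because its hydrogen lies in the alkene plane and is not abstracted.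

**Compound list**
1 | (5E,9E)-6,10,14-trimethylpentadeca-5,9,13-trien-2-one (farnesylacetone) | CC(=O)CC/C=C(\C)CC/C=C(\C)CCC=C(C)C | starting material
2 | potassium (5E,9E)-6,10,14-trimethylpentadeca-1,5,9,13-tetraen-2-olate | [K+].[O-]C(=C)CC/C=C(\C)CC/C=C(\C)CCC=C(C)C | intermediate
3 | (5E,9E)-1-hydroxy-6,10,14-trimethylpentadeca-5,9,13-trien-2-one | OCC(=O)CC/C=C(\C)CC/C=C(\C)CCC=C(C)C | intermediate
4 | (triphenylphosphoranylidene)ketene | O=C=C=P(c1ccccc1)(c1ccccc1)c1ccccc1 | starting material
5 | (5E,9E)-6,10,14-trimethyl-2-oxopentadeca-5,9,13-trien-1-yl (triphenylphosphoranylidene)acetate | O=C(C=P(c1ccccc1)(c1ccccc1)c1ccccc1)OCC(=O)CC/C=C(\C)CC/C=C(\C)CCC=C(C)C | intermediate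
6 | 4-[(3E,7E)-4,8,12-trimethyltrideca-3,7,11-trien-1-yl]furan-2(5H)-one | O=C1C=C(CC/C=C(\C)CC/C=C(\C)CCC=C(C)C)CO1 | intermediate
7 | (5R,9R,10R)-labda-7,13-dien-15,16-olide; 4-{2-[(1R,4aR,8aR)-2,5,5,8a-tetramethyl-1,4,4a,5,6,7,8,8a-octahydronaphthalen-1-yl]ethyl}furan-2(5H)-one | CC1=CC[C@@H]2C(C)(C)CCC[C@@]2(C)[C@@H]1CCC1=CC(=O)OC1 | intermediate
8 | (5R,9R,10R,13R)-13-(4,4,5,5-tetramethyl-1,3,2-dioxaborolan-2-yl)labd-7-en-15,16-olide (boron where the hydroxyl of 9 will stand) | CC1=CC[C@@H]2C(C)(C)CCC[C@@]2(C)[C@@H]1CC[C@@]1(B3OC(C)(C)C(C)(C)O3)COC(=O)C1 | intermediate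
9 | (5R,9R,10R,13S)-13-hydroxylabd-7-en-15,16-olide | CC1=CC[C@@H]2C(C)(C)CCC[C@@]2(C)[C@@H]1CC[C@@]1(O)COC(=O)C1 | intermediate
10 | (5R,9R,10S,13S)-13-hydroxy-6-oxolabd-7-en-15,16-olide | CC1=CC(=O)[C@@H]2C(C)(C)CCC[C@@]2(C)[C@@H]1CC[C@@]1(O)COC(=O)C1 | intermediate
11 | (5R,6S,9R,10S,13S)-6,13-dihydroxylabd-7-en-15,16-olide (6-OH cis to the C10 methyl) | CC1=C[C@H](O)[C@@H]2C(C)(C)CCC[C@@]2(C)[C@@H]1CC[C@@]1(O)COC(=O)C1 | intermediate
12 | (5R,6R,7R,10R,13S)-7-hydroperoxy-6,13-dihydroxylabd-8-en-15,16-olide (OOH trans to the C10 methyl) | CC1=C(CC[C@@]2(O)COC(=O)C2)[C@]2(C)CCCC(C)(C)[C@H]2[C@@H](O)[C@@H]1OO | intermediate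
13 | (5R,6R,7R,10R,13S)-7-(acetylperoxy)-6,13-dihydroxylabd-8-en-15,16-olide | CC1=C(CC[C@@]2(O)COC(=O)C2)[C@]2(C)CCCC(C)(C)[C@H]2[C@@H](O)[C@@H]1OOC(C)=O | intermediate
14 | (5R,6R,10R,13S)-6,13-dihydroxy-7-oxolabd-8-en-15,16-olide; (4S)-4-hydroxy-4-{2-[(4R,4aR,8aR)-4-hydroxy-2,5,5,8a-tetramethyl-3-oxo-3,4,4a,5,6,7,8,8a-octahydronaphthalen-1-yl]ethyl}oxolan-2-one | CC1=C(CC[C@@]2(O)COC(=O)C2)[C@]2(C)CCCC(C)(C)[C@H]2[C@@H](O)C1=O | target

**Summary**
Total step count: 7. Longest linear sequence: 7 steps (1 to 14).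

Steps most likely to fail:

Step 3 (the proposed new bicyclisation). Enantioselectivity and the position of the new alkene are both untested on a chain that ends in a butenolide. The fallback sets out from 6 and comes back at 7. Compound 6 is cyclised without asymmetric induction in FSO3H/2-nitropropane at −78 °C, the known superacid cyclisation of farnesyl-type chains that ends at the 7-ene. This gives 7 as a racemate together with its mirror image, (5S,9S,10S)-labda-7,13-dien-15,16-olide F1. The two are separated by preparative chromatography on a chiral stationary phase (supercritical CO2/MeOH), and 7 goes on to step 4.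

Step 5 (allylic oxidation). The tertiary allylic H-9 and the C8 methyl compete with C6. The fallback sets out from 9 and comes back at 10. mCPBA (NaHCO3, CH2Cl2, 0 °C) epoxidises the 7,8-alkene from the face opposite the C10 methyl to give the 7,8-epoxide F2. PhSeNa (from (PhSe)2 and NaBH4, EtOH) opens it at C7 to the trans hydroxy selenide F3. H2O2 gives the selenoxide F4, which eliminates in the flask towards C6 to the tertiary allylic alcohol F5 (Sharpless–Lauer sequence). [pyH][CrO3Cl] in CH2Cl2 then brings about the oxidative 1,3-transposition (Dauben–Babler) to enone 10.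

Step 7 (ene reaction and dehydration). The C6 hydroxyl may steer singlet oxygen to the wrong face, and the C8 methyl may give up a hydrogen in place of H-9. The fallback sets out from 11 and comes back at 14. VO(acac)2/t-BuOOH (CH2Cl2, 0 °C) gives, by hydroxyl-directed epoxidation, the epoxy alcohol F6 with the oxirane cis to the C6 hydroxyl. Al(Oi-Pr)3 in refluxing toluene isomerises the epoxide to the exocyclic allylic alcohol F7, since only the C8 methyl offers a hydrogen on the oxirane face. MnO2 (CH2Cl2) oxidises only the allylic C7 hydroxyl to give the exo-methylene ketone F8. RhCl3·3H2O in EtOH at 80 °C moves the alkene into the ring to give 14.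

**Further compounds**
F1 | step 3 | (5S,9S,10S)-labda-7,13-dien-15,16-olide (mirror image of 7) | CC1=CC[C@H]2C(C)(C)CCC[C@]2(C)[C@H]1CCC1=CC(=O)OC1
F2 | step 5 | (13S)-7,8-epoxy-13-hydroxy-ent-labdan-15,16-olide, oxirane oxygen trans to the C10 methyl | C[C@]12O[C@H]1C[C@@H]3C(C)(C)CCC[C@@]3(C)[C@@H]2CC[C@@]1(O)COC(=O)C1
F3 | step 5 | (13S)-8,13-dihydroxy-7-(phenylselanyl)-ent-labdan-15,16-olide, 8-OH trans and 7-SePh cis to the C10 methyl | C[C@]1(O)[C@H]([Se]c2ccccc2)C[C@@H]3C(C)(C)CCC[C@@]3(C)[C@@H]1CC[C@@]1(O)COC(=O)C1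
F4 | step 5 | (13S)-8,13-dihydroxy-7-(phenylseleninyl)-ent-labdan-15,16-olide (selenoxide of F3) | C[C@]1(O)[C@H]([Se](=O)c2ccccc2)C[C@@H]3C(C)(C)CCC[C@@]3(C)[C@@H]1CC[C@@]1(O)COC(=O)C1
F5 | step 5 | (13S)-8,13-dihydroxy-ent-labd-6-en-15,16-olide, 8-OH trans to the C10 methyl | C[C@]1(O)C=C[C@@H]2C(C)(C)CCC[C@@]2(C)[C@@H]1CC[C@@]1(O)COC(=O)C1
F6 | step 7 | (13S)-7,8-epoxy-6,13-dihydroxy-ent-labdan-15,16-olide, oxirane oxygen and 6-OH both cis to the C10 methyl | C[C@@]12O[C@@H]1[C@H](O)[C@@H]3C(C)(C)CCC[C@@]3(C)[C@@H]2CC[C@@]1(O)COC(=O)C1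
F7 | step 7 | (13S)-6,7,13-trihydroxy-ent-labd-8(17)-en-15,16-olide, 6-OH and 7-OH both cis to the C10 methyl | C=C1[C@H](O)[C@H](O)[C@@H]2C(C)(C)CCC[C@@]2(C)[C@@H]1CC[C@@]1(O)COC(=O)C1
F8 | step 7 | (13S)-6,13-dihydroxy-7-oxo-ent-labd-8(17)-en-15,16-olide, 6-OH cis to the C10 methyl | C=C1C(=O)[C@H](O)[C@@H]2C(C)(C)CCC[C@@]2(C)[C@@H]1CC[C@@]1(O)COC(=O)C1
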